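(The readings stem from a simulated flask for an exercise, noise included.)

A small charge of free base, 0.79 equiv in cedar, left 82% of the electrophile at 90.0 min. The 1.7 equiv in oak left 80%, a gap of 2 percentage points against a scatter of 1.5 points per reading.

| setting | cedar | oak | Thursday's | Sunday's | Wednesday's |
|---|---|---|---|---|---|
| electrophile | 0.40 M | 0.40 M | 0.40 M | 0.40 M | 0.40 M |
| free base | 0.79 equiv | 1.7 equiv | 1.50 equiv | 2.00 equiv | 2.50 equiv |
| protonated nucleophile | 1 equiv | 1 equiv | 1.00 equiv | 1.00 equiv | 1.00 equiv |
| remark | run made earlier | run made earlier |  |  |  |
| time |  |  | 1.5 h | 1.5 h | 1.5 h |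

| run | time / min | electrophile / % | target / % |
|---|---|---|---|
| cedar | 8.00 | 96 | 8 |
| cedar | 15.0 | 93 | 6 |
| cedar | 25.0 | 91 | 8 |
| cedar | 50.0 | 87 | 8 |
| cedar | 90.0 | 82 | 14 |
| oak | 8.00 | 97 | 4 |
| oak | 15.0 | 91 | 6 |
| oak | 25.0 | 89 | 12 |
| oak | 50.0 | 86 | 14 |
| oak | 90.0 | 80 | 17 |

(readings scatter by 1.5 percentage points)

- part of the electrophile that has reacted at the end, Thursday's
- part of the electrophile that has reacted at the end, Sunday's
- part of the electrophile that has reacted at the end, Wednesday's
- what raising the equivalents of free base from its lowest to its highest value here does to the part of the electrophile that has reacted (changes below 5 percentage points count as none) (it rises / no change / it falls)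



The fraction left is the quantity to reckon with. Its log-left, minus the logarithm of that fraction, is compared between two flasks at one time:

log-left, cedar = 0.198
log-left, oak = 0.223
log-left ratio, oak over cedar = 1.12

The log-left ratio tells how many times as far one flask has gone as another at the same time; unity means equally far. From cedar to oak a factor of 2.15 in free base bought 1.12, and the gap behind it is smaller than the 2.1 points standard deviation of a difference of two readings, so these readings show free base as a weak lever.

Is one number enough? In a pseudo-first-order flask, log-left grows in step with time. Cedar's readings grew by a factor of 2.10 from 25.0 min to 90.0 min, less than the time factor of 3.60. So the ratio serves at one time, and the new flasks stop at 1.5 h, the time of the last readings.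

Applying the ratio once more from oak to Wednesday's, a smaller step in free base, gives this reckoning's high figure:

reacted = 22.1%

That stands 4.2 points above the part reacted in cedar, less than the 5 points margin, so this reckoning expects no change.

The forecast, lower than this reckoning for Wednesday's, gave 20%, 20.5% and 21%, and no change, judging that “the rate depends little on base”.

The flasks give 18.9%, 18.8% and 18.8%: no change.

    nucleophile + acid set free ⇌ protonated nucleophile, settled at all times (K = 47.0 M⁻¹)
    target ⇌ isomer of the product (K = 0.110, k = 9.04 × 10⁻⁴ s⁻¹)
    acid set free + free base ⇌ salt of the base, settled at all times (K = 1670 M⁻¹)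
    electrophile + nucleophile → acid set free + target (k = 4.04 × 10⁻⁴ M⁻¹ s⁻¹)
    2 nucleophile → self-condensation product (k = 0.00182 M⁻¹ s⁻¹)

Wednesday's over Thursday's has a log-left ratio of 0.994, beside the 1.12 read from oak and cedar. In Sunday's, the path to target had half of its turnover up to 1.5 h done by 0.301 h, and self-condensation had 74% of its own behind it by 0.300 h. By 1.50 h, Sunday's [nucleophile] stood at 0.0302 M, with free base at 41% of its charge. A flask like Sunday's but with 2.50 equiv of protonated nucleophile had 25.0% of its electrophile reacted, a log-left ratio against Sunday's of 1.38, more than the 1.12 of oak over cedar.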